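**Strategy.** With the side chain numbered C1' (ArOCH2), C2'/C3' (oxirane CH and CCH3), C4' (CH2), C5' (ring CH–O of the oxolanone), C6' (CH2), C7' (C(OH)CH3) and C8' (C=O), the route rests on cutting C5'–C6' and C5'–O. The feature used is that C5' is a hydrogen-bearing carbinol carbon of the lactone ring lying between the C4' and C6' methylenes. One lithiation–borylation–oxidation joins both halves and sets C5' by reagent control, closing no ring. Its precursors are Z-alkenyl carbamate 8, whose OCH2 carbon becomes C5', and pinacol boronate 13, which carries C6' on boron and C7'/C8' as a diol acetonide.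

Key step: step 9

Assumption: (+)-sparteine is taken to be purchasable, and the locants C1' to C8' defined above are used for every intermediate.

**Fragment A: carbamate 8**

Step 1
Reactants: 1 but-3-yn-1-ol
Product: 2 but-3-yn-1-yl N,N-diisopropylcarbamate
Conditions: iPr2NCOCl, Et3N, DCM, reflux
Reagents that add atoms: N,N-diisopropylcarbamoyl chloride, CC(C)N(C(C)C)C(=O)Cl
Why: O-carbamoylation of a primary alcohol by nucleophilic acyl substitution on a carbamoyl chloride, to which the terminal alkyne is inert.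

Step 2
Reactants: 2 but-3-yn-1-yl N,N-diisopropylcarbamate
Product: 4 methyl 5-[(diisopropylcarbamoyl)oxy]pent-2-ynoate, via lithium acetylide 3 (not isolated)
Conditions: n-BuLi, THF, −78 °C; ClCO2Me, −78 → 0 °C
Reagents that add atoms: methyl chloroformate, COC(=O)Cl
Why: Deprotonation of the terminal alkyne by n-BuLi at −78 °C is much faster than attack on the hindered diisopropylcarbamate, and C-acylation of the acetylide by the chloroformate gives the alkynoate, whose ester carbon is C1'.

Step 3
Reactants: 4 methyl 5-[(diisopropylcarbamoyl)oxy]pent-2-ynoate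
Product: 6 methyl (2Z)-5-[(diisopropylcarbamoyl)oxy]-3-methylpent-2-enoate, via alkenyl(methyl)cuprate 5 (not isolated)
Conditions: Me2CuLi (from CuI, 2 MeLi), THF, −78 °C; MeOH, −78 °C; aq NH4Cl
Reagents that add atoms: lithium dimethylcuprate Me2CuLi, [Li+].C[Cu-]C
Why: Conjugate syn-carbocupration of a 2-alkynoate puts methyl on C3' and copper on C2' on the same side, and protonation at −78 °C with retention leaves the C4' chain cis to C1', which fixes the Z alkene that the cis-oxirane needs.

Step 4
Reactants: 6 methyl (2Z)-5-[(diisopropylcarbamoyl)oxy]-3-methylpent-2-enoate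
Product: 7 (3Z)-5-hydroxy-3-methylpent-3-en-1-yl N,N-diisopropylcarbamate
Conditions: i-Bu2AlH, DCM, −78 °C; aq potassium sodium tartrate KNaC4H4O6
Reagents that add atoms: none
Why: 1,2-Reduction of the enoate to the allylic alcohol by i-Bu2AlH at −78 °C, where the hindered N,N-diisopropylcarbamate is not reduced and the alkene geometry is untouched.

Step 5
Reactants: 7 (3Z)-5-hydroxy-3-methylpent-3-en-1-yl N,N-diisopropylcarbamate
Product: 8 (3Z)-3-methyl-5-[(triisopropylsilyl)oxy]pent-3-en-1-yl N,N-diisopropylcarbamate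
Conditions: TIPSCl, imidazole, DMF, rt
Reagents that add atoms: chlorotriisopropylsilane, CC(C)[Si](Cl)(C(C)C)C(C)C
Why: Imidazole-promoted silylation of the primary allylic alcohol gives a bulky ether that resists sBuLi, is too poor a leaving group for SN2' closure onto C3' by the later C5' organolithium, and survives aqueous acetic acid.

**Fragment B: boronate 13**

Step 6
Reactants: 9 2-methylprop-2-en-1-ol
Product: 10 [(2S)-2-methyloxiran-2-yl]methanol
Conditions: Ti(OiPr)4 (cat.), L-(+)-DET (cat.), cumene hydroperoxide, 4 Å MS, DCM, −20 °C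
Reagents that add atoms: cumene hydroperoxide, CC(C)(OO)c1ccccc1
Why: Katsuki–Sharpless asymmetric epoxidation, in which the titanium L-(+)-tartrate complex delivers oxygen to one enantiotopic face (the sense that gives 2S epoxy alcohols from primary allylic alcohols) and so sets the quaternary carbon that becomes C7'.

Step 7
Reactants: 10 [(2S)-2-methyloxiran-2-yl]methanol; 11 bis(pinacolato)diboron
Product: 12 (2R)-2-methyl-3-(4,4,5,5-tetramethyl-1,3,2-dioxaborolan-2-yl)propane-1,2-diol
Conditions: CuI (cat.), Xantphos (cat.), LiOtBu (cat.), MeOH, THF, rt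
Reagents that add atoms: none
Why: Copper-catalysed borylative ring opening of a terminal epoxide, in which the Cu–Bpin species attacks the unsubstituted oxirane carbon in an SN2 manner so that the quaternary centre is untouched (the descriptor changes only because boron lowers the rank of C6').

Step 8
Reactants: 12 (2R)-2-methyl-3-(4,4,5,5-tetramethyl-1,3,2-dioxaborolan-2-yl)propane-1,2-diol
Product: 13 4,4,5,5-tetramethyl-2-{[(4R)-2,2,4-trimethyl-1,3-dioxolan-4-yl]methyl}-1,3,2-dioxaborolane
Conditions: 2,2-dimethoxypropane, PPTS (cat.), DCM, rt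
Reagents that add atoms: 2,2-dimethoxypropane, COC(C)(C)OC
Why: Acid-catalysed transketalisation of the 1,2-diol (acetonide formation) removes both acidic protons and leaves only a ketal oxygen β to boron.

**Union**

Step 9
Reactants: 8 (3Z)-3-methyl-5-[(triisopropylsilyl)oxy]pent-3-en-1-yl N,N-diisopropylcarbamate; 13 4,4,5,5-tetramethyl-2-{[(4R)-2,2,4-trimethyl-1,3-dioxolan-4-yl]methyl}-1,3,2-dioxaborolane
Product: 17 (2S,4Z)-4-methyl-6-[(triisopropylsilyl)oxy]-1-[(4R)-2,2,4-trimethyl-1,3-dioxolan-4-yl]hex-4-en-2-ol, via lithiated carbamate 14 (not isolated), via boronate complex 15 (not isolated), via secondary boronic ester 16 (not isolated)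
Conditions: sBuLi, (+)-sparteine, Et2O, −78 °C; 13, −78 °C, then 35 °C; NaOH, H2O2, THF/H2O, 0 °C → rt
Reagents that add atoms: hydrogen peroxide, OO
Why: sBuLi bound to (+)-sparteine removes the pro-R hydrogen of the OCH2 group of 8 to give the configurationally stable α-oxy organolithium 14, which 13 borylates with retention to boronate complex 15; on warming, the C6' methylene migrates from boron to C5' anti to the departing carbamate (1,2-metallate shift, inversion) to give 16, and alkaline H2O2 replaces boron by oxygen with retention. The closest known reaction type is the lithiation–borylation–oxidation of primary O-alkyl N,N-diisopropylcarbamates with primary alkyl pinacol boronic esters, a Matteson-type homologation with a chiral carbenoid, of which 13 is a new β-oxygenated substrate. No ring is closed. The one new stereocentre, C5', is controlled by the chiral diamine, which distinguishes the enantiotopic hydrogens, and the three following events are stereospecific, so 17 should be 5'S, the arrangement that is named 5'R in the target once C3' carries oxygen. Selectivity for the C5' hydrogens over the allylic C4' and C1' hydrogens is secured by the carbamate carbonyl, which binds the base next to the OCH2 group, by the bulk of the TIPS ether and by using no excess of sBuLi. Migration rather than β-elimination from 15 is secured by the C7' oxygen being a ketal oxygen, a poor leaving group, and by adding no Lewis acid.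

**Endgame**

Step 10
Reactants: 17 (2S,4Z)-4-methyl-6-[(triisopropylsilyl)oxy]-1-[(4R)-2,2,4-trimethyl-1,3-dioxolan-4-yl]hex-4-en-2-ol
Product: 18 (2R,4S,6Z)-2,6-dimethyl-8-[(triisopropylsilyl)oxy]oct-6-ene-1,2,4-triol
Conditions: AcOH/THF/H2O, 40 °C
Reagents that add atoms: none
Why: Acid-catalysed hydrolysis of the isopropylidene ketal under conditions mild enough to keep the primary TIPS ether and the alkene.

Step 11
Reactants: 18 (2R,4S,6Z)-2,6-dimethyl-8-[(triisopropylsilyl)oxy]oct-6-ene-1,2,4-triol
Product: 20 (3R,5S)-3-hydroxy-3-methyl-5-{(2Z)-2-methyl-4-[(triisopropylsilyl)oxy]but-2-en-1-yl}oxolan-2-one, via lactol 19 (not isolated)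
Conditions: TEMPO (cat.), PhI(OAc)2, DCM, rt
Reagents that add atoms: none
Why: TEMPO/PhI(OAc)2 oxidative lactonisation of a 1,4-diol, in which the oxoammonium salt oxidises only the primary C8' alcohol, the C5' hydroxyl traps the aldehyde as five-membered lactol 19 and a second oxidation gives the γ-lactone, with the tertiary C7' hydroxyl, the alkene and both stereocentres untouched.

Step 12
Reactants: 20 (3R,5S)-3-hydroxy-3-methyl-5-{(2Z)-2-methyl-4-[(triisopropylsilyl)oxy]but-2-en-1-yl}oxolan-2-one
Product: 21 (3R,5S)-3-hydroxy-5-[(2Z)-4-hydroxy-2-methylbut-2-en-1-yl]-3-methyloxolan-2-one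
Conditions: Bu4NF, AcOH, THF, 0 °C → rt
Reagents that add atoms: none
Why: Fluoride-induced cleavage of the silyl ether, buffered with acetic acid so that the lactone is not exposed to strong base.

Step 13
Reactants: 21 (3R,5S)-3-hydroxy-5-[(2Z)-4-hydroxy-2-methylbut-2-en-1-yl]-3-methyloxolan-2-one
Product: 22 (3R,5R)-3-hydroxy-5-{[(2R,3S)-3-(hydroxymethyl)-2-methyloxiran-2-yl]methyl}-3-methyloxolan-2-one
Conditions: Ti(OiPr)4, L-(+)-DET, t-BuOOH, 4 Å MS, DCM, −20 °C
Reagents that add atoms: tert-butyl hydroperoxide, CC(C)(C)OO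
Why: Katsuki–Sharpless asymmetric epoxidation of a Z-trisubstituted primary allylic alcohol, in which stoichiometric titanium L-(+)-tartrate (to allow for binding of the α-hydroxy lactone) delivers oxygen to the face that gives 2'S, the Z geometry then dictating 3'R, so that both oxirane centres are set by the reagent and not by the remote C5' centre.

Step 14
Reactants: 22 (3R,5R)-3-hydroxy-5-{[(2R,3S)-3-(hydroxymethyl)-2-methyloxiran-2-yl]methyl}-3-methyloxolan-2-one; 23 umbelliferone
Product: 24 7-{[(2S,3R)-3-{[(2R,4R)-4-hydroxy-4-methyl-5-oxooxolan-2-yl]methyl}-3-methyloxiran-2-yl]methoxy}-2H-chromen-2-one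
Conditions: PPh3, DIAD, THF, 0 °C → rt
Reagents that add atoms: none
Why: Mitsunobu etherification, in which the acidic phenol protonates the betaine and its phenoxide displaces the oxyphosphonium group at primary C1' in an SN2 manner, while the tertiary C7' hydroxyl cannot be activated and the oxirane is stable under these neutral conditions.

**Compound list**

1 | but-3-yn-1-ol | C#CCCO | starting material
2 | but-3-yn-1-yl N,N-diisopropylcarbamate | C#CCCOC(=O)N(C(C)C)C(C)C | intermediate
3 | lithium acetylide of 2 (formed in the flask) | [Li]C#CCCOC(=O)N(C(C)C)C(C)C | intermediate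
4 | methyl 5-[(diisopropylcarbamoyl)oxy]pent-2-ynoate | COC(=O)C#CCCOC(=O)N(C(C)C)C(C)C | intermediate
5 | lithium alkenyl(methyl)cuprate from syn addition to 4, copper on C2' cis to the new methyl (formed in the flask) | [Li+].C/C(CCOC(=O)N(C(C)C)C(C)C)=C(/C(=O)OC)[Cu-]C | intermediate
6 | methyl (2Z)-5-[(diisopropylcarbamoyl)oxy]-3-methylpent-2-enoate | C/C(CCOC(=O)N(C(C)C)C(C)C)=C/C(=O)OC | intermediate
7 | (3Z)-5-hydroxy-3-methylpent-3-en-1-yl N,N-diisopropylcarbamate | C/C(CCOC(=O)N(C(C)C)C(C)C)=C/CO | intermediate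
8 | (3Z)-3-methyl-5-[(triisopropylsilyl)oxy]pent-3-en-1-yl N,N-diisopropylcarbamate | C/C(CCOC(=O)N(C(C)C)C(C)C)=C/CO[Si](C(C)C)(C(C)C)C(C)C | intermediate
9 | 2-methylprop-2-en-1-ol | C=C(C)CO | starting material
10 | [(2S)-2-methyloxiran-2-yl]methanol | C[C@]1(CO)CO1 | intermediate
11 | bis(pinacolato)diboron | CC1(C)OB(OC1(C)C)B1OC(C)(C)C(C)(C)O1 | starting material
12 | (2R)-2-methyl-3-(4,4,5,5-tetramethyl-1,3,2-dioxaborolan-2-yl)propane-1,2-diol | C[C@](O)(CO)CB1OC(C)(C)C(C)(C)O1 | intermediate
13 | 4,4,5,5-tetramethyl-2-{[(4R)-2,2,4-trimethyl-1,3-dioxolan-4-yl]methyl}-1,3,2-dioxaborolane | CC1(C)OB(C[C@]2(C)COC(C)(C)O2)OC1(C)C | intermediate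
14 | (1R)-1-lithio derivative of 8, present as its (+)-sparteine complex (formed in the flask) | C/C(C[C@@H]([Li])OC(=O)N(C(C)C)C(C)C)=C/CO[Si](C(C)C)(C(C)C)C(C)C | intermediate
15 | lithium boronate complex of 14 and 13, C5' R (formed in the flask) | [Li+].C/C(C[C@H](OC(=O)N(C(C)C)C(C)C)[B-]1(C[C@]2(C)COC(C)(C)O2)OC(C)(C)C(C)(C)O1)=C/CO[Si](C(C)C)(C(C)C)C(C)C | intermediate
16 | secondary pinacol boronic ester with boron on C5' (5'S) after 1,2-migration (formed in the flask) | C/C(C[C@@H](C[C@]1(C)COC(C)(C)O1)B2OC(C)(C)C(C)(C)O2)=C/CO[Si](C(C)C)(C(C)C)C(C)C | intermediate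
17 | (2S,4Z)-4-methyl-6-[(triisopropylsilyl)oxy]-1-[(4R)-2,2,4-trimethyl-1,3-dioxolan-4-yl]hex-4-en-2-ol | C/C(C[C@H](O)C[C@]1(C)COC(C)(C)O1)=C/CO[Si](C(C)C)(C(C)C)C(C)C | intermediate
18 | (2R,4S,6Z)-2,6-dimethyl-8-[(triisopropylsilyl)oxy]oct-6-ene-1,2,4-triol | C/C(C[C@H](O)C[C@@](C)(O)CO)=C/CO[Si](C(C)C)(C(C)C)C(C)C | intermediate
19 | (3R,5S)-3-methyl-5-{(2Z)-2-methyl-4-[(triisopropylsilyl)oxy]but-2-en-1-yl}oxolane-2,3-diol, lactol as either anomer (formed in the flask) | C/C(C[C@H]1C[C@@](C)(O)C(O)O1)=C/CO[Si](C(C)C)(C(C)C)C(C)C | intermediate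
20 | (3R,5S)-3-hydroxy-3-methyl-5-{(2Z)-2-methyl-4-[(triisopropylsilyl)oxy]but-2-en-1-yl}oxolan-2-one | C/C(C[C@H]1C[C@@](C)(O)C(=O)O1)=C/CO[Si](C(C)C)(C(C)C)C(C)C | intermediate
21 | (3R,5S)-3-hydroxy-5-[(2Z)-4-hydroxy-2-methylbut-2-en-1-yl]-3-methyloxolan-2-one | C/C(C[C@H]1C[C@@](C)(O)C(=O)O1)=C/CO | intermediate
22 | (3R,5R)-3-hydroxy-5-{[(2R,3S)-3-(hydroxymethyl)-2-methyloxiran-2-yl]methyl}-3-methyloxolan-2-one | C[C@]1(C[C@H]2C[C@@](C)(O)C(=O)O2)O[C@H]1CO | intermediate
23 | umbelliferone (7-hydroxy-2H-chromen-2-one) | O=c1ccc2ccc(O)cc2o1 | starting material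
24 | 7-{[(2S,3R)-3-{[(2R,4R)-4-hydroxy-4-methyl-5-oxooxolan-2-yl]methyl}-3-methyloxiran-2-yl]methoxy}-2H-chromen-2-one | C[C@]1(C[C@H]2C[C@@](C)(O)C(=O)O2)O[C@H]1COc1ccc2ccc(=O)oc2c1 | target

**Step count.** Total: 14 steps. Longest linear sequence: 11 steps (steps 1–5, then 9–14); the boronate arm (steps 6–8) is three steps.

**Steps most likely to fail**

Step 9. The β-branched boronate 13 may be captured slowly by the bulky diamine-bound organolithium. During the long warm period that carbamate departure needs, the boronate complex may lose its β-oxygen by opening of the dioxolane, or fall back to its components, instead of undergoing the 1,2-shift. The fallback gives C5' a better leaving group so that the shift runs below room temperature. It sets out from 8: LiAlH4 (THF, reflux) cleaves the carbamate to (3Z)-3-methyl-5-[(triisopropylsilyl)oxy]pent-3-en-1-ol F1, and NaH followed by 2,4,6-triisopropylbenzoyl chloride (THF) gives (3Z)-3-methyl-5-[(triisopropylsilyl)oxy]pent-3-en-1-yl 2,4,6-triisopropylbenzoate F2. sBuLi/(+)-sparteine (Et2O, −78 °C) then gives the (1R)-lithiated benzoate F3, which 13 converts into the lithium boronate complex F4. F4 should rearrange between −40 °C and room temperature, without heating or Lewis acid, to the secondary boronic ester 16, where the route is rejoined before the oxidation to 17.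

Step 7. The lithium alkoxide of the hydroxy epoxide may open a second epoxide, and the β-alkoxy boronate formed in the flask may undergo boron–oxygen syn-elimination back to 9 before it is protonated. The fallback brings boron in only after both oxygens are masked. It sets out from 10: LiI/AcOH (THF, 0 °C) opens the oxirane at its CH2 carbon to (2S)-3-iodo-2-methylpropane-1,2-diol F5, and 2,2-dimethoxypropane/PPTS gives (4S)-4-(iodomethyl)-2,2,4-trimethyl-1,3-dioxolane F6. Copper-catalysed borylation of this primary iodide (CuI, PPh3, LiOMe, 11, DMF, rt) gives 13, where the route is rejoined.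

Step 11. PhI(OAc)2 may cleave the C7'–C8' glycol, or the α-hydroxy aldehyde may be degraded before the C5' hydroxyl traps it. The fallback oxidises to the acid with an oxidant that does not cleave glycols and lactonises in a separate operation. It sets out from 18: TEMPO (cat.), NaOCl (cat.) and NaClO2 (MeCN, pH 6.7 phosphate buffer, 35 °C) give (2R,4S,6Z)-2,4-dihydroxy-2,6-dimethyl-8-[(triisopropylsilyl)oxy]oct-6-enoic acid F7, which should close to 20 on warming with PPTS in toluene; the route is rejoined at 20.

**Further compounds**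

F1 | step 9 | (3Z)-3-methyl-5-[(triisopropylsilyl)oxy]pent-3-en-1-ol | C/C(CCO)=C/CO[Si](C(C)C)(C(C)C)C(C)C
F2 | step 9 | (3Z)-3-methyl-5-[(triisopropylsilyl)oxy]pent-3-en-1-yl 2,4,6-triisopropylbenzoate | C/C(CCOC(=O)c1c(C(C)C)cc(C(C)C)cc1C(C)C)=C/CO[Si](C(C)C)(C(C)C)C(C)C
F3 | step 9 | (1R)-1-lithio derivative of F2, as its (+)-sparteine complex | C/C(C[C@@H]([Li])OC(=O)c1c(C(C)C)cc(C(C)C)cc1C(C)C)=C/CO[Si](C(C)C)(C(C)C)C(C)C
F4 | step 9 | lithium boronate complex of F3 and 13 | [Li+].C/C(C[C@H](OC(=O)c1c(C(C)C)cc(C(C)C)cc1C(C)C)[B-]1(C[C@]2(C)COC(C)(C)O2)OC(C)(C)C(C)(C)O1)=C/CO[Si](C(C)C)(C(C)C)C(C)C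
F5 | step 7 | (2S)-3-iodo-2-methylpropane-1,2-diol | C[C@](O)(CO)CI
F6 | step 7 | (4S)-4-(iodomethyl)-2,2,4-trimethyl-1,3-dioxolane | C[C@@]1(CI)COC(C)(C)O1
F7 | step 11 | (2R,4S,6Z)-2,4-dihydroxy-2,6-dimethyl-8-[(triisopropylsilyl)oxy]oct-6-enoic acid | C/C(C[C@H](O)C[C@@](C)(O)C(=O)O)=C/CO[Si](C(C)C)(C(C)C)C(C)C
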